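**Retrosynthetic overview**
- The target comes from its di-O-acetate by methanolysis of the two aryl acetates.
- The pyranone is cut by a (3+3) heteroannulation at C4–C5 and O1–C2. Ring atoms O1, C6 (with ethyl) and C5 (with methyl) are the enol of symmetrical pentan-3-one; C2–C3–C4 is a malonyl unit whose C3 already carries the benzylic CH2. The partners are the arylmethyl malonyl dichloride and the trimethylsilyl enol ether of pentan-3-one.
- The dichloride comes from the benzylmalonic acid, reached via its mono-allyl ester from a Meldrum's acid adduct. That adduct is made by reductive alkylation with the hexasubstituted benzaldehyde diacetate, so both phenols are masked before any malonyl carbonyl exists.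
- The arene comes from 5-methoxyresorcinol, using its mirror plane: prenyl goes to the carbon between the two oxygens, the (R)-2-methylbutanoyl group (chiral pool, Weinreb amide) to one of the two equivalent remaining carbons, and formyl to the last C–H.
- Ring order: the benzene ring is bought; the pyranone is the only ring formed, in the penultimate step.

Key step: step 13

Remark: the malonyl carbon of 18 is a freely epimerising stereocentre carried as a mixture, and the double-bond geometry of 22 is immaterial because both enol carbons end as sp2 ring atoms; (R)-2-methylbutanoic acid is taken as available in enantiopure form.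

Step 1
Reactants: 1 5-methoxyresorcinol
Product: 2 1-methoxy-3,5-bis(methoxymethoxy)benzene
Conditions: NaH, MOMCl, DMF, 0 °C to rt
Reagents that add atoms: chloromethyl methyl ether, COCCl
Why: Williamson-type O-alkylation of both phenoxides installs MOM ethers, which protect the phenols and serve as directing groups for the two ring lithiations that follow.

Step 2
Reactants: 2 1-methoxy-3,5-bis(methoxymethoxy)benzene
Product: 4 5-methoxy-1,3-bis(methoxymethoxy)-2-(3-methylbut-2-enyl)benzene, via aryllithium 3 (not isolated)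
Conditions: n-BuLi, THF, 0 °C; then CuI (10 mol%), prenyl bromide, −78 °C to rt
Reagents that add atoms: 1-bromo-3-methylbut-2-ene (prenyl bromide), CC(C)=CCBr
Why: Directed ortho-metalation is expected at the carbon flanked by both OMOM groups, where two acetal oxygens chelate lithium and acidify the C–H more than at the OMOM/OMe-flanked sites, and copper-catalysed allylic substitution at the unhindered primary carbon of prenyl bromide then places the linear prenyl group on the mirror plane of the ring.

Step 3
Reactants: 5 (R)-2-methylbutanoic acid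
Product: 7 (2R)-N-methoxy-N,2-dimethylbutanamide, via acyl imidazolide 6 (not isolated)
Conditions: CDI, CH2Cl2, rt; then MeNHOMe·HCl, rt
Reagents that add atoms: N,O-dimethylhydroxylamine hydrochloride, CNOC.Cl
Why: Amide coupling through the acyl imidazolide, in which a simple α-branched alkanoic acid has neither an oxazolone nor a ketene path to racemisation under these conditions, so the R centre of 5 is kept.

Step 4
Reactants: 4 5-methoxy-1,3-bis(methoxymethoxy)-2-(3-methylbut-2-enyl)benzene; 7 (2R)-N-methoxy-N,2-dimethylbutanamide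
Product: 10 (2R)-1-[6-methoxy-2,4-bis(methoxymethoxy)-3-(3-methylbut-2-enyl)phenyl]-2-methylbutan-1-one, via aryllithium 8 (not isolated), via lithium hemiaminal adduct 9 (not isolated)
Conditions: n-BuLi (1.05 equiv), TMEDA, THF, 0 °C; then 7, −78 to 0 °C; aq. NH4Cl
Reagents that add atoms: none
Why: The second directed ortho-metalation can only take one of the two mirror-related C–H bonds between OMOM and OMe, so no regiochemical choice arises, and the Weinreb ketone synthesis stops at the chelated tetrahedral adduct 9, which releases the ketone only on quench, so the R stereocentre from 5 passes unchanged into the ketone.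

Step 5
Reactants: 10 (2R)-1-[6-methoxy-2,4-bis(methoxymethoxy)-3-(3-methylbut-2-enyl)phenyl]-2-methylbutan-1-one
Product: 11 (2R)-1-[2,4-dihydroxy-6-methoxy-3-(3-methylbut-2-enyl)phenyl]-2-methylbutan-1-one
Conditions: 3 M HCl, MeOH, rt
Reagents that add atoms: none
Why: Acid-catalysed acetal exchange of the two aryl MOM ethers with methanol frees both phenols at room temperature, where a prenyl group flanked by two phenols on this acylphloroglucinol pattern and a hindered ketone with a tertiary α-carbon are expected to persist if the reaction is stopped at completion.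

Step 6
Reactants: 11 (2R)-1-[2,4-dihydroxy-6-methoxy-3-(3-methylbut-2-enyl)phenyl]-2-methylbutan-1-one
Product: 13 2,4-dihydroxy-6-methoxy-5-[(2R)-2-methylbutanoyl]-3-(3-methylbut-2-enyl)benzaldehyde, via aryl iminium chloride 12 (not isolated)
Conditions: POCl3, DMF, MeCN, 0 °C to rt; then aq. NaOAc
Reagents that add atoms: N,N-dimethylformamide, CN(C)C=O; water, O
Why: Vilsmeier–Haack formylation can only take the single remaining ring C–H, which is ortho to one hydroxyl, ortho to the methoxy group and para to the other hydroxyl, and the ketone cannot divert the reagent into chromone formation because its α-carbon is tertiary.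

Step 7
Reactants: 13 2,4-dihydroxy-6-methoxy-5-[(2R)-2-methylbutanoyl]-3-(3-methylbut-2-enyl)benzaldehyde
Product: 14 2,4-diacetoxy-6-methoxy-5-[(2R)-2-methylbutanoyl]-3-(3-methylbut-2-enyl)benzaldehyde
Conditions: Ac2O, pyridine, DMAP (cat.), CH2Cl2, 0 °C to rt
Reagents that add atoms: acetic anhydride, CC(=O)OC(C)=O
Why: DMAP-catalysed O-acetylation overcomes the hydrogen bonding of both phenols to their neighbouring carbonyl groups, and the weak bases used are not expected to enolise the hindered ketone, so both phenols are masked before the malonyl unit is attached.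

Step 8
Reactants: 14 2,4-diacetoxy-6-methoxy-5-[(2R)-2-methylbutanoyl]-3-(3-methylbut-2-enyl)benzaldehyde; 15 Meldrum's acid
Product: 17 5-[[2,4-diacetoxy-6-methoxy-5-[(2R)-2-methylbutanoyl]-3-(3-methylbut-2-enyl)phenyl]methyl]-2,2-dimethyl-1,3-dioxane-4,6-dione, via arylidene Meldrum's acid 16 (not isolated)
Conditions: diethyl 2,6-dimethyl-1,4-dihydropyridine-3,5-dicarboxylate (Hantzsch ester), L-proline (20 mol%), CH2Cl2, rt
Reagents that add atoms: none
Why: Knoevenagel condensation with the highly acidic Meldrum's acid, followed in the same flask by Hantzsch ester transfer hydrogenation of the electron-poor arylidene 16 (three-component reductive alkylation), gives the monoalkylated Meldrum's acid without any base strong enough to cleave the aryl acetates.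

Step 9
Reactants: 17 5-[[2,4-diacetoxy-6-methoxy-5-[(2R)-2-methylbutanoyl]-3-(3-methylbut-2-enyl)phenyl]methyl]-2,2-dimethyl-1,3-dioxane-4,6-dione
Product: 18 2-[[2,4-diacetoxy-6-methoxy-5-[(2R)-2-methylbutanoyl]-3-(3-methylbut-2-enyl)phenyl]methyl]-3-oxo-3-(prop-2-enyloxy)propanoic acid
Conditions: allyl alcohol (10 equiv), toluene, 85 °C
Reagents that add atoms: prop-2-en-1-ol (allyl alcohol), C=CCO
Why: Thermal alcoholysis of a 5-monosubstituted Meldrum's acid opens the dioxanedione with loss of acetone to the malonic half ester under neutral conditions, below the temperature of decarboxylation and without the aqueous acid or base that would strip the aryl acetates.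

Step 10
Reactants: 18 2-[[2,4-diacetoxy-6-methoxy-5-[(2R)-2-methylbutanoyl]-3-(3-methylbut-2-enyl)phenyl]methyl]-3-oxo-3-(prop-2-enyloxy)propanoic acid
Product: 19 2-[[2,4-diacetoxy-6-methoxy-5-[(2R)-2-methylbutanoyl]-3-(3-methylbut-2-enyl)phenyl]methyl]propanedioic acid
Conditions: Pd(PPh3)4 (5 mol%), PhNHMe, THF, rt
Reagents that add atoms: none
Why: Tsuji–Trost deallylation, in which zerovalent palladium ionises the allyl ester to a π-allyl complex that N-methylaniline captures, frees the second carboxylic acid at room temperature and neutral pH, leaving the aryl acetates, the prenyl group (not an allylic ester) and the unheated malonic acid intact.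

Step 11
Reactants: 19 2-[[2,4-diacetoxy-6-methoxy-5-[(2R)-2-methylbutanoyl]-3-(3-methylbut-2-enyl)phenyl]methyl]propanedioic acid
Product: 20 2-[[2,4-diacetoxy-6-methoxy-5-[(2R)-2-methylbutanoyl]-3-(3-methylbut-2-enyl)phenyl]methyl]propanedioyl dichloride
Conditions: (COCl)2, DMF (cat.), CH2Cl2, 0 °C to rt; volatiles removed, used crude
Reagents that add atoms: oxalyl chloride, ClC(=O)C(=O)Cl
Why: Acyl chloride formation by the chloroiminium species from oxalyl chloride and catalytic DMF converts both acids at or below room temperature with only gaseous by-products, and the acetates prevent either phenol from lactonising onto the acyl chlorides.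

Step 12
Reactants: 21 pentan-3-one
Product: 22 (Z)-3-(trimethylsilyloxy)pent-2-ene
Conditions: TMSCl, NaI, Et3N, MeCN, rt
Reagents that add atoms: chlorotrimethylsilane, C[Si](C)(C)Cl
Why: Soft enolisation and O-silylation by Me3SiI formed in the flask gives the thermodynamic silyl enol ether, and the symmetry of pentan-3-one allows only one constitution.

Step 13
Reactants: 20 2-[[2,4-diacetoxy-6-methoxy-5-[(2R)-2-methylbutanoyl]-3-(3-methylbut-2-enyl)phenyl]methyl]propanedioyl dichloride; 22 (Z)-3-(trimethylsilyloxy)pent-2-ene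
Product: 25 3-[[2,4-diacetoxy-6-methoxy-5-[(2R)-2-methylbutanoyl]-3-(3-methylbut-2-enyl)phenyl]methyl]-6-ethyl-4-hydroxy-5-methylpyran-2-one, via chlorocarbonyl ketene 23 (not isolated), via diketo acid chloride 24 (not isolated)
Conditions: 22 (2.5 equiv), CH2Cl2, −78 °C to rt
Reagents that add atoms: none
Why: The monosubstituted malonyl dichloride loses HCl to the chlorocarbonyl ketene 23, whose ketene carbon is attacked by the nucleophilic carbon of the silyl enol ether, forming C4–C5 with loss of Me3SiCl to give 24. The enol oxygen of the pentanone-derived carbonyl in 24 then closes onto the remaining acyl chloride in a 6-exo-trig lactonisation (O1–C2), and tautomerisation gives the aromatic 4-hydroxypyran-2-one. The closest known reaction type is the condensation of malonyl dichlorides or chlorocarbonyl ketenes with silyl enol ethers and enolisable ketones to 4-hydroxy-2-pyranones. No stereocentre is formed and the existing R centre is not involved. The step needs one enol regiochemistry, which the symmetrical ketone gives without choice (methyl on C5, ethyl on C6), and it needs the aryl ketone and the phenols to stay out, which the di-ortho-substituted ketone with its tertiary α-carbon and the two acetates secure, while the C3 substituent blocks a second malonylation. O-acylation of the enol ether first would converge on the same ring by intramolecular C-acylation; pentan-3-one freed by HCl is itself a competent partner; low temperature and excess enol ether limit addition of HCl to the prenyl alkene.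

Step 14
Reactants: 25 3-[[2,4-diacetoxy-6-methoxy-5-[(2R)-2-methylbutanoyl]-3-(3-methylbut-2-enyl)phenyl]methyl]-6-ethyl-4-hydroxy-5-methylpyran-2-one
Product: 26 3-[[2,4-dihydroxy-6-methoxy-5-[(2R)-2-methylbutanoyl]-3-(3-methylbut-2-enyl)phenyl]methyl]-6-ethyl-4-hydroxy-5-methylpyran-2-one
Conditions: K2CO3 (3 equiv), MeOH, 0 °C; then 1 M HCl to pH 3, 0 °C
Reagents that add atoms: none
Why: Carbonate-mediated methanolysis (transesterification) of the two aryl acetates proceeds after the pyranone hydroxyl and the phenols are deprotonated, which shields the lactone from ring opening and the ketone α-C–H from exchange, so the R centre is retained, and the cold, brief acidification avoids cyclisation of the prenyl group onto a phenol.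

**Compound list**
1 | 5-methoxyresorcinol | COc1cc(O)cc(O)c1 | starting material
2 | 1-methoxy-3,5-bis(methoxymethoxy)benzene | COCOc1cc(OC)cc(OCOC)c1 | intermediate
3 | [4-methoxy-2,6-bis(methoxymethoxy)phenyl]lithium | [Li]c1c(OCOC)cc(OC)cc1OCOC | intermediate
4 | 5-methoxy-1,3-bis(methoxymethoxy)-2-(3-methylbut-2-enyl)benzene | COCOc1cc(OC)cc(OCOC)c1CC=C(C)C | intermediate
5 | (R)-2-methylbutanoic acid | CC[C@@H](C)C(=O)O | starting material
6 | (2R)-1-(imidazol-1-yl)-2-methylbutan-1-one | CC[C@@H](C)C(=O)n1ccnc1 | intermediate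
7 | (2R)-N-methoxy-N,2-dimethylbutanamide | CC[C@@H](C)C(=O)N(C)OC | intermediate
8 | [6-methoxy-2,4-bis(methoxymethoxy)-3-(3-methylbut-2-enyl)phenyl]lithium | [Li]c1c(OC)cc(OCOC)c(CC=C(C)C)c1OCOC | intermediate
9 | lithium (2R)-1-[methoxy(methyl)amino]-1-[6-methoxy-2,4-bis(methoxymethoxy)-3-(3-methylbut-2-enyl)phenyl]-2-methylbutan-1-olate | CC[C@@H](C)C(O[Li])(N(C)OC)c1c(OC)cc(OCOC)c(CC=C(C)C)c1OCOC | intermediate
10 | (2R)-1-[6-methoxy-2,4-bis(methoxymethoxy)-3-(3-methylbut-2-enyl)phenyl]-2-methylbutan-1-one | COc1cc(OCOC)c(CC=C(C)C)c(OCOC)c1C(=O)[C@H](C)CC | intermediate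
11 | (2R)-1-[2,4-dihydroxy-6-methoxy-3-(3-methylbut-2-enyl)phenyl]-2-methylbutan-1-one | COc1cc(O)c(CC=C(C)C)c(O)c1C(=O)[C@H](C)CC | intermediate
12 | N-[[2,4-dihydroxy-6-methoxy-5-[(2R)-2-methylbutanoyl]-3-(3-methylbut-2-enyl)phenyl]methylidene]-N-methylmethanaminium chloride | COc1c(C=[N+](C)C)c(O)c(CC=C(C)C)c(O)c1C(=O)[C@H](C)CC.[Cl-] | intermediate
13 | 2,4-dihydroxy-6-methoxy-5-[(2R)-2-methylbutanoyl]-3-(3-methylbut-2-enyl)benzaldehyde | COc1c(C=O)c(O)c(CC=C(C)C)c(O)c1C(=O)[C@H](C)CC | intermediate
14 | 2,4-diacetoxy-6-methoxy-5-[(2R)-2-methylbutanoyl]-3-(3-methylbut-2-enyl)benzaldehyde | COc1c(C=O)c(OC(C)=O)c(CC=C(C)C)c(OC(C)=O)c1C(=O)[C@H](C)CC | intermediate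
15 | Meldrum's acid (2,2-dimethyl-1,3-dioxane-4,6-dione) | CC1(C)OC(=O)CC(=O)O1 | starting material
16 | 5-[[2,4-diacetoxy-6-methoxy-5-[(2R)-2-methylbutanoyl]-3-(3-methylbut-2-enyl)phenyl]methylidene]-2,2-dimethyl-1,3-dioxane-4,6-dione | COc1c(C=C2C(=O)OC(C)(C)OC2=O)c(OC(C)=O)c(CC=C(C)C)c(OC(C)=O)c1C(=O)[C@H](C)CC | intermediate
17 | 5-[[2,4-diacetoxy-6-methoxy-5-[(2R)-2-methylbutanoyl]-3-(3-methylbut-2-enyl)phenyl]methyl]-2,2-dimethyl-1,3-dioxane-4,6-dione | COc1c(CC2C(=O)OC(C)(C)OC2=O)c(OC(C)=O)c(CC=C(C)C)c(OC(C)=O)c1C(=O)[C@H](C)CC | intermediate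
18 | 2-[[2,4-diacetoxy-6-methoxy-5-[(2R)-2-methylbutanoyl]-3-(3-methylbut-2-enyl)phenyl]methyl]-3-oxo-3-(prop-2-enyloxy)propanoic acid | COc1c(CC(C(=O)O)C(=O)OCC=C)c(OC(C)=O)c(CC=C(C)C)c(OC(C)=O)c1C(=O)[C@H](C)CC | intermediate
19 | 2-[[2,4-diacetoxy-6-methoxy-5-[(2R)-2-methylbutanoyl]-3-(3-methylbut-2-enyl)phenyl]methyl]propanedioic acid | COc1c(CC(C(=O)O)C(=O)O)c(OC(C)=O)c(CC=C(C)C)c(OC(C)=O)c1C(=O)[C@H](C)CC | intermediate
20 | 2-[[2,4-diacetoxy-6-methoxy-5-[(2R)-2-methylbutanoyl]-3-(3-methylbut-2-enyl)phenyl]methyl]propanedioyl dichloride | COc1c(CC(C(=O)Cl)C(=O)Cl)c(OC(C)=O)c(CC=C(C)C)c(OC(C)=O)c1C(=O)[C@H](C)CC | intermediate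
21 | pentan-3-one | CCC(=O)CC | starting material
22 | (Z)-3-(trimethylsilyloxy)pent-2-ene | C/C=C(/CC)O[Si](C)(C)C | intermediate
23 | 2-[[2,4-diacetoxy-6-methoxy-5-[(2R)-2-methylbutanoyl]-3-(3-methylbut-2-enyl)phenyl]methyl]-3-oxoprop-2-enoyl chloride (chlorocarbonyl ketene) | COc1c(CC(=C=O)C(=O)Cl)c(OC(C)=O)c(CC=C(C)C)c(OC(C)=O)c1C(=O)[C@H](C)CC | intermediate
24 | 2-[[2,4-diacetoxy-6-methoxy-5-[(2R)-2-methylbutanoyl]-3-(3-methylbut-2-enyl)phenyl]methyl]-4-methyl-3,5-dioxoheptanoyl chloride | CCC(=O)C(C)C(=O)C(Cc1c(OC(C)=O)c(CC=C(C)C)c(OC(C)=O)c(C(=O)[C@H](C)CC)c1OC)C(=O)Cl | intermediate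
25 | 3-[[2,4-diacetoxy-6-methoxy-5-[(2R)-2-methylbutanoyl]-3-(3-methylbut-2-enyl)phenyl]methyl]-6-ethyl-4-hydroxy-5-methylpyran-2-one | CCc1oc(=O)c(Cc2c(OC(C)=O)c(CC=C(C)C)c(OC(C)=O)c(C(=O)[C@H](C)CC)c2OC)c(O)c1C | intermediate
26 | 3-[[2,4-dihydroxy-6-methoxy-5-[(2R)-2-methylbutanoyl]-3-(3-methylbut-2-enyl)phenyl]methyl]-6-ethyl-4-hydroxy-5-methylpyran-2-one (CNP0233274.1) | CCc1oc(=O)c(Cc2c(O)c(CC=C(C)C)c(O)c(C(=O)[C@H](C)CC)c2OC)c(O)c1C | target

**Step count and risks**
Total step count: 14. Longest linear sequence: 12 steps (steps 1, 2, 4 to 11, 13 and 14, from 1); steps 3 and 12 are side branches.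

Steps most likely to fail:

1. Step 13. Protodesilylation of the enol ether by the HCl that the reaction liberates, self-condensation of the chlorocarbonyl ketene and addition of HCl across the prenyl double bond may outrun the C-acylation. The fallback sets out from 14 and 22 and closes the pyranone before it is joined to the arene. Enol ether 22 and unsubstituted malonyl dichloride (Et2O, −78 °C to rt, enol ether in excess) should give 6-ethyl-4-hydroxy-5-methylpyran-2-one F1 by the same annulation in its simplest form. F1 is then joined to aldehyde 14 by three-component reductive alkylation (L-proline, Hantzsch ester, CH2Cl2, rt). This passes through the arylidene pyran-2,4-dione F2, which the dihydropyridine reduces in the flask, and comes back to the route at 25.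

2. Step 6. Acid-promoted cyclisation of the prenyl group onto a neighbouring phenol, or too slow a substitution at the acyl-deactivated and doubly flanked ring position, may defeat the electrophilic formylation. The fallback sets out from 4 and brings in the formyl carbon by lithiation before the phenols are freed. Lithiation of 4 to 8 as in step 4 and quenching with DMF should give 6-methoxy-2,4-bis(methoxymethoxy)-3-(3-methylbut-2-enyl)benzaldehyde F3. Condensation with N,N'-dimethylethane-1,2-diamine masks the aldehyde as 2-[6-methoxy-2,4-bis(methoxymethoxy)-3-(3-methylbut-2-enyl)phenyl]-1,3-dimethylimidazolidine F4. n-BuLi then metalates the last ring C–H, between OMe and OMOM, to give the aryllithium F5, and amide 7 converts it into the imidazolidine-masked ketone F6. Aqueous HCl in MeOH removes both MOM groups and the aminal together, and the sequence comes back to the route at 13.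

3. Step 8. Slow condensation at the di-ortho-substituted aldehyde may let loss of the neighbouring acetate and lactonisation of the freed phenol onto the Meldrum's acid ring compete. The fallback sets out from 14 and makes the benzyl–malonyl bond by SN2 alkylation. NaBH(OAc)3 reduces the aldehyde selectively, under mildly acidic conditions that suppress acetyl migration, to the benzyl alcohol F7. CBr4 and PPh3 (Appel reaction) give the benzyl bromide F8. The sodium salt of diallyl malonate (NaH, THF, 0 °C) is alkylated to the diallyl benzylmalonate F9. Double deallylation with Pd(PPh3)4 and N-methylaniline comes back to the route at 19, bypassing steps 8 and 9.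

**Further compounds**
F1 | step 13 | 6-ethyl-4-hydroxy-5-methylpyran-2-one | CCc1oc(=O)cc(O)c1C
F2 | step 13 | 3-[[2,4-diacetoxy-6-methoxy-5-[(2R)-2-methylbutanoyl]-3-(3-methylbut-2-enyl)phenyl]methylidene]-6-ethyl-5-methylpyran-2,4-dione | CCC1=C(C)C(=O)C(=Cc2c(OC(C)=O)c(CC=C(C)C)c(OC(C)=O)c(C(=O)[C@H](C)CC)c2OC)C(=O)O1
F3 | step 6 | 6-methoxy-2,4-bis(methoxymethoxy)-3-(3-methylbut-2-enyl)benzaldehyde | COc1cc(OCOC)c(CC=C(C)C)c(OCOC)c1C=O
F4 | step 6 | 2-[6-methoxy-2,4-bis(methoxymethoxy)-3-(3-methylbut-2-enyl)phenyl]-1,3-dimethylimidazolidine | COc1cc(OCOC)c(CC=C(C)C)c(OCOC)c1C1N(C)CCN1C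
F5 | step 6 | [3-(1,3-dimethylimidazolidin-2-yl)-2-methoxy-4,6-bis(methoxymethoxy)-5-(3-methylbut-2-enyl)phenyl]lithium | [Li]c1c(OC)c(C2N(C)CCN2C)c(OCOC)c(CC=C(C)C)c1OCOC
F6 | step 6 | (2R)-1-[3-(1,3-dimethylimidazolidin-2-yl)-2-methoxy-4,6-bis(methoxymethoxy)-5-(3-methylbut-2-enyl)phenyl]-2-methylbutan-1-one | COc1c(C2N(C)CCN2C)c(OCOC)c(CC=C(C)C)c(OCOC)c1C(=O)[C@H](C)CC
F7 | step 8 | [3-acetoxy-2-(hydroxymethyl)-1-methoxy-6-[(2R)-2-methylbutanoyl]-4-(3-methylbut-2-enyl)phen-5-yl] acetate (benzyl alcohol from 14) | COc1c(CO)c(OC(C)=O)c(CC=C(C)C)c(OC(C)=O)c1C(=O)[C@H](C)CC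
F8 | step 8 | benzyl bromide from F7 | COc1c(CBr)c(OC(C)=O)c(CC=C(C)C)c(OC(C)=O)c1C(=O)[C@H](C)CC
F9 | step 8 | diallyl 2-[[2,4-diacetoxy-6-methoxy-5-[(2R)-2-methylbutanoyl]-3-(3-methylbut-2-enyl)phenyl]methyl]propanedioate | COc1c(CC(C(=O)OCC=C)C(=O)OCC=C)c(OC(C)=O)c(CC=C(C)C)c(OC(C)=O)c1C(=O)[C@H](C)CC
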